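**Strategy.** The route rests on one disconnection. The N1–C8a bond of the pyrrolidine ring and the C3a–prenyl bond are cut together, which flattens the cis-fused aminal to an achiral tryptamine. The feature exploited is the N8–C8a–C3a unit of the indoline ring. In the aromatic precursor it is an enamine, so C3a is nucleophilic and C8a turns electrophilic as soon as C3a is alkylated. An enantioselective palladium-catalysed dearomative prenylation of the N-Boc tryptamine of a bromo-furo[2,3-e]indole thus sets the quaternary carbon, the aminal carbon and the pyrrolidine ring (C3a, C3, C2, N1, C8a) in one operation. The precursor comes from Sonogashira annulation, Bartoli indolisation and sulfamidate opening.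

Key step: step 6

Numbering remark: tetracycles carry pyrroloindoline numbering (N1, C2, C3, C3a, C3b, C4–C7, C7a, N8, C8a). The furan is fused through its oxygen at C4 and through carbon at C5, and bromine sits on C7. Indole numbering (C2, C3) is used for the reacting carbons of 12.

Assumption: the sense of induction of the phosphoramidite cannot be assigned in advance for this substrate. The ligand antipode that sends prenyl to the Re face of indole C3 is taken, and both antipodes are available from (R)- or (S)-BINOL.

**Step 1**
Reactants: 1 4-bromo-3-nitrophenol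
Product: 2 4-bromo-2-iodo-5-nitrophenol
Conditions: NIS (1.05 equiv), p-TsOH·H2O (10 mol%), MeCN, 0 °C to rt
Reagents that add atoms: N-iodosuccinimide, O=C1CCC(=O)N1I
Why: Electrophilic aromatic iodination directed by the hydroxyl group; its para position carries bromine and the ortho position between OH and NO2 is crowded, so iodine should enter at the open ortho carbon (C6 of 1).

**Step 2**
Reactants: 2 4-bromo-2-iodo-5-nitrophenol; 3 2-methylbut-3-yn-2-ol
Product: 5 2-(5-bromo-6-nitro-1-benzofuran-2-yl)propan-2-ol, via alkynylphenol 4 (not isolated)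
Conditions: PdCl2(PPh3)2 (2 mol%), CuI (4 mol%), Et3N (3 equiv), DMF, rt then 60 °C
Reagents that add atoms: none
Why: Sonogashira coupling at the C–I bond, which adds to palladium far faster than C–Br, gives 4, whose phenoxide adds 5-endo-dig to the distal alkyne carbon activated by the para nitro group and so closes the furan ring.

**Step 3**
Reactants: 5 2-(5-bromo-6-nitro-1-benzofuran-2-yl)propan-2-ol; 6 vinylmagnesium bromide
Product: 9 2-(5-bromo-6H-furo[2,3-e]indol-2-yl)propan-2-ol, via nitrosoarene 7 (not isolated), via O-vinylhydroxylamine 8 (not isolated)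
Conditions: 6 (4.2 equiv, 1 M in THF), THF, −45 °C; sat. aq. NH4Cl
Reagents that add atoms: none
Why: Bartoli indole synthesis, in which the ortho bromine drives the [3,3]-sigmatropic shift of 8 onto the only free ortho carbon (benzofuran C7), so a single 7-bromoindole regioisomer should form; one extra equivalent of 6 is consumed by the alcohol.

**Step 4**
Reactants: 9 2-(5-bromo-6H-furo[2,3-e]indol-2-yl)propan-2-ol; 10 tert-butyl 1,2,3-oxathiazolidine-3-carboxylate 2,2-dioxide
Product: 12 tert-butyl N-{2-[5-bromo-2-(2-hydroxypropan-2-yl)-6H-furo[2,3-e]indol-8-yl]ethyl}carbamate, via N-sulfamate 11 (not isolated)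
Conditions: MeMgCl (2.3 equiv), CuCl (1 equiv), CH2Cl2/THF, −20 °C; 10 (1.2 equiv), −20 to 0 °C; then 10% aq. citric acid, rt
Reagents that add atoms: none
Why: C3-selective alkylation of the magnesiated indole in the presence of CuCl by SN2 opening of the cyclic sulfamidate at its O–CH2 carbon, with the tight N–Mg bond and the flanking bromine disfavouring N-alkylation, followed by mild acid hydrolysis of the N-acyl sulfamate 11.

**Step 5**
Reactants: 13 3-methylbut-2-en-1-ol (prenol)
Product: 14 methyl 3-methylbut-2-en-1-yl carbonate
Conditions: ClCO2Me (1.2 equiv), pyridine (1.5 equiv), CH2Cl2, 0 °C to rt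
Reagents that add atoms: methyl chloroformate, COC(=O)Cl
Why: O-acylation of a primary allylic alcohol with a chloroformate under pyridine catalysis.

**Step 6**
Reactants: 12 tert-butyl N-{2-[5-bromo-2-(2-hydroxypropan-2-yl)-6H-furo[2,3-e]indol-8-yl]ethyl}carbamate; 14 methyl 3-methylbut-2-en-1-yl carbonate
Product: 16 (3aS,8aS)-N1-Boc-7-bromo-3a-prenyl furo-fused hexahydropyrrolo[2,3-b]indole, via indolenine 15 (not isolated)
Conditions: Pd2(dba)3·CHCl3 (2.5 mol%), BINOL-derived chiral monodentate phosphoramidite (11 mol%), 14 (1.2 equiv), CH2Cl2, 0 °C to rt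
Reagents that add atoms: none
Why: Zerovalent palladium ionises 14 with loss of CO2 and methoxide to a cationic η3-prenyl complex, the enamine carbon C3 of the indole attacks its CH2 terminus to give indolenine 15, and the carbamate N–H, deprotonated by the methoxide, adds to the C=N carbon. The closest known reaction type is the palladium-catalysed asymmetric allylic alkylation run as a dearomative prenylation–cyclisation cascade on tryptamine carbamates. The pyrrolidine ring closes 5-exo-trig, N1 attacking C8a while the C8a=N8 π bond opens towards N8 outside the new ring. C3a is controlled by the chiral phosphoramidite on palladium, which should leave only the Re face of C3 open to the allyl terminus, and C8a is controlled by C3a, because the two-carbon tether can deliver N1 only to the face of C8a on which it lies, which makes the ring fusion cis and puts H8a on the side of the prenyl group. The step needs C3 over N attack, linear over branched attack and a single prenylation: the bromine next to the ring nitrogen shields and deactivates it in 12 and in 16, the furan oxygen at C4 enriches C3 without crowding it, and the dimethyl terminus of the allyl ligand is the more hindered one. The C–Br bond of the electron-rich arene should not add to phosphoramidite-bound zerovalent palladium at room temperature, and the tertiary alcohol is too hindered to be allylated.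

**Step 7**
Reactants: 16 (3aS,8aS)-N1-Boc-7-bromo-3a-prenyl furo-fused hexahydropyrrolo[2,3-b]indole
Product: 17 target, (3aS,8aS)-7-bromo-1-methyl-3a-prenyl furo-fused hexahydropyrrolo[2,3-b]indole
Conditions: LiAlH4 (6 equiv), THF, 60 °C; aq. potassium sodium tartrate
Reagents that add atoms: none
Why: Hydride reduction of a carbamate to an N-methylamine, in which the Boc carbonyl carbon becomes the N-methyl carbon, while the aminal stays closed and the electron-rich aryl bromide should be reduced more slowly, so neither stereocentre is touched.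

**Compound list**
1 | 4-bromo-3-nitrophenol | Oc1ccc(Br)c([N+](=O)[O-])c1 | starting material
2 | 4-bromo-2-iodo-5-nitrophenol | Oc1cc([N+](=O)[O-])c(Br)cc1I | intermediate
3 | 2-methylbut-3-yn-2-ol | CC(C)(O)C#C | starting material
4 | 4-bromo-2-(3-hydroxy-3-methylbut-1-yn-1-yl)-5-nitrophenol (not isolated) | CC(C)(O)C#Cc1cc(Br)c([N+](=O)[O-])cc1O | intermediate
5 | 2-(5-bromo-6-nitro-1-benzofuran-2-yl)propan-2-ol | CC(C)(O)c1cc2cc(Br)c([N+](=O)[O-])cc2o1 | intermediate
6 | vinylmagnesium bromide | C=C[Mg]Br | starting material
7 | 2-(5-bromo-6-nitroso-1-benzofuran-2-yl)propan-2-ol (not isolated, drawn as the free alcohol) | CC(C)(O)c1cc2cc(Br)c(N=O)cc2o1 | intermediate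
8 | 2-{5-bromo-6-[(ethenyloxy)amino]-1-benzofuran-2-yl}propan-2-ol (not isolated, drawn in neutral form) | CC(C)(O)c1cc2cc(Br)c(NOC=C)cc2o1 | intermediate
9 | 2-(5-bromo-6H-furo[2,3-e]indol-2-yl)propan-2-ol (indole with Br at C7, furan O on C4, furan carbon on C5) | CC(C)(O)c1cc2cc(Br)c3[nH]ccc3c2o1 | intermediate
10 | tert-butyl 1,2,3-oxathiazolidine-3-carboxylate 2,2-dioxide | CC(C)(C)OC(=O)N1CCOS1(=O)=O | starting material
11 | N-Boc-N-sulfo derivative of tryptamine 12 (not isolated, drawn as the acid) | CC(C)(C)OC(=O)N(CCc1c[nH]c2c(Br)cc3cc(C(C)(C)O)oc3c12)S(=O)(=O)O | intermediate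
12 | tert-butyl N-{2-[5-bromo-2-(2-hydroxypropan-2-yl)-6H-furo[2,3-e]indol-8-yl]ethyl}carbamate | CC(C)(C)OC(=O)NCCc1c[nH]c2c(Br)cc3cc(C(C)(C)O)oc3c12 | intermediate
13 | 3-methylbut-2-en-1-ol (prenol) | CC(C)=CCO | starting material
14 | methyl 3-methylbut-2-en-1-yl carbonate | CC(C)=CCOC(=O)OC | intermediate
15 | tert-butyl N-{2-[(8S)-5-bromo-2-(2-hydroxypropan-2-yl)-8-(3-methylbut-2-en-1-yl)-8H-furo[2,3-e]indol-8-yl]ethyl}carbamate (indolenine, not isolated) | CC(C)=CC[C@@]1(CCNC(=O)OC(C)(C)C)C=Nc2c(Br)cc3cc(C(C)(C)O)oc3c21 | intermediate
16 | (3aS,8aS)-N1-Boc-7-bromo-3a-prenyl-1,2,3,3a,8,8a-hexahydropyrrolo[2,3-b]indole fused at C4 (O) and C5 (C) to a furan that bears 2-hydroxypropan-2-yl next to oxygen; prenyl and H8a cis | CC(C)=CC[C@@]12CCN(C(=O)OC(C)(C)C)[C@@H]1Nc1c(Br)cc3cc(C(C)(C)O)oc3c12 | intermediate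
17 | (3aS,8aS)-7-bromo-1-methyl-3a-prenyl-1,2,3,3a,8,8a-hexahydropyrrolo[2,3-b]indole fused at C4 (O) and C5 (C) to a furan that bears 2-hydroxypropan-2-yl next to oxygen | CC(C)=CC[C@@]12CCN(C)[C@@H]1Nc1c(Br)cc3cc(C(C)(C)O)oc3c12 | target

**Total step count:** 7. **Longest linear sequence:** 6 (steps 1, 2, 3, 4, 6, 7).

**Steps most likely to fail**

Step 6. The peri oxygen at C4 and the bromine at C7 may erode facial discrimination. Attack may also leak to the branched terminus of the allyl ligand or to nitrogen. The fallback sets out from 12 and comes back at 16. It removes the regiochemical question by transferring a symmetrical allyl group and building the prenyl terminus afterwards.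
- 12 is treated with allyl alcohol and 9-hexyl-9-borabicyclo[3.3.1]nonane in CH2Cl2 at 4 °C.
- The catalyst is Pd2(dba)3·CHCl3 with the C2-symmetric bis(2-diphenylphosphinobenzamide) of enantiopure 11,12-diamino-9,10-dihydro-9,10-ethanoanthracene.
- This should give the (3aS,8aS)-C3a-allyl N1-Boc pyrroloindoline F1 through the same C3 attack and 5-exo-trig closure.
- Cross-metathesis of F1 with 2-methylbut-2-ene (second-generation Grubbs catalyst, CH2Cl2, 40 °C) then turns allyl into prenyl and gives 16.

Step 3. The Grignard reagent may reduce the nitro group to the aniline stage, or add elsewhere on the nitroarene, so that little material passes through the sigmatropic shift. The fallback sets out from 5 and comes back at 9. It builds the pyrrole ring by alkynylation and hydroamination instead.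
- Fe powder and NH4Cl in EtOH/H2O at 70 °C should reduce 5 to 2-(6-amino-5-bromo-1-benzofuran-2-yl)propan-2-ol F2.
- NIS in MeCN at 0 °C should iodinate the only free carbon ortho to the amine, giving 2-(6-amino-5-bromo-7-iodo-1-benzofuran-2-yl)propan-2-ol F3.
- Sonogashira coupling with trimethylsilylacetylene (PdCl2(PPh3)2, CuI, Et3N, rt) should give 2-{6-amino-5-bromo-7-[(trimethylsilyl)ethynyl]-1-benzofuran-2-yl}propan-2-ol F4.
- TBAF in refluxing THF should remove silicon and close the pyrrole ring 5-endo-dig to 9.

Step 7. Three things may go wrong: hydride may remove the bromine, reduction of the hindered tert-butyl carbamate may stall, and the aminal may open reductively under the forcing conditions. The fallback sets out from 16 and comes back at 17. It replaces reduction of the carbamate by its removal, with the methyl carbon supplied separately.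
- TMSOTf and 2,6-lutidine in CH2Cl2 at 0 °C should give the N1-trimethylsilyl carbamate O-trimethylsilyl ether F5.
- K2CO3 in MeOH should cleave both silyl groups, with loss of CO2, to the N1-H pyrroloindoline F6.
- Aqueous formaldehyde and NaBH(OAc)3 in 1,2-dichloroethane at rt should methylate only the aliphatic N1 and give 17, because N8 is a hindered and weakly basic ortho-bromoaniline.

**Further compounds**
F1 | step 6 | (3aS,8aS)-N1-Boc-3a-allyl-7-bromo furo-fused hexahydropyrrolo[2,3-b]indole (16 with allyl in place of prenyl) | C=CC[C@@]12CCN(C(=O)OC(C)(C)C)[C@@H]1Nc1c(Br)cc3cc(C(C)(C)O)oc3c12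
F2 | step 3 | 2-(6-amino-5-bromo-1-benzofuran-2-yl)propan-2-ol | CC(C)(O)c1cc2cc(Br)c(N)cc2o1
F3 | step 3 | 2-(6-amino-5-bromo-7-iodo-1-benzofuran-2-yl)propan-2-ol | CC(C)(O)c1cc2cc(Br)c(N)c(I)c2o1
F4 | step 3 | 2-{6-amino-5-bromo-7-[(trimethylsilyl)ethynyl]-1-benzofuran-2-yl}propan-2-ol | CC(C)(O)c1cc2cc(Br)c(N)c(C#C[Si](C)(C)C)c2o1
F5 | step 7 | (3aS,8aS)-N1-(trimethylsilyloxycarbonyl) O-trimethylsilyl ether of the N1-H pyrroloindoline | CC(C)=CC[C@@]12CCN(C(=O)O[Si](C)(C)C)[C@@H]1Nc1c(Br)cc3cc(C(C)(C)O[Si](C)(C)C)oc3c12
F6 | step 7 | N1-H pyrroloindoline (3aS,8aR by CIP ranking, same spatial arrangement as 16 and 17) | CC(C)=CC[C@@]12CCN[C@@H]1Nc1c(Br)cc3cc(C(C)(C)O)oc3c12
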